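## Retrosynthetic overview

1. Target ⇐ one syn-hydrogenation of a (Z)-2-aryl-3-benzylbutenedioic acid 4-methyl ester, which sets both stereocentres at once, then loss of two silyl ethers.
2. (Z)-Half-ester ⇐ singlet-oxygen dearomatisation and fragmentation of a 2-methoxy-3-benzyl-4-arylfuran: the OMe carbon becomes CO2Me, the CH carbon becomes CO2H, and the ring dictates the Z geometry.
3. Methoxyfuran ⇐ 3-benzyl-4-arylbutenolide ⇐ Negishi coupling of a 3-benzyltetronic acid triflate with the arylzinc made from 4-bromophenol.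
4. 3-Benzyltetronic acid ⇐ tetronic acid + 3-silyloxy-4-prenylbenzaldehyde (reductive alkylation); aldehyde ⇐ 4-bromo-3-hydroxybenzaldehyde + prenylstannane.
5. Rings: both benzene rings are bought and no ring of the target is made; the only ring events are aromatisation of the bought lactone ring to a furan and its oxidative opening.

Assumption: the SMILES is read as the (2R,3R) isomer, and every compound marked as starting material is taken as bought.

## Route

Step 1
Reactants: 1 4-bromo-3-hydroxybenzaldehyde; 2 tributyl(3-methylbut-2-en-1-yl)stannane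
Product: 3 3-hydroxy-4-(3-methylbut-2-en-1-yl)benzaldehyde
Conditions: Pd(PPh3)4 (5 mol%), DMF, 90 °C
Reagents that add atoms: none
Why: Stille cross-coupling, in which zerovalent palladium inserts into the C–Br bond para to the formyl group and reductive elimination at the less hindered primary allyl terminus gives the linear prenyl arene; the free phenol is tolerated and no stereocentre is formed.

Step 2
Reactants: 3 3-hydroxy-4-(3-methylbut-2-en-1-yl)benzaldehyde
Product: 4 3-[(tert-butyldimethylsilyl)oxy]-4-(3-methylbut-2-en-1-yl)benzaldehyde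
Conditions: TBSCl, imidazole, DMF, 0 °C → rt
Reagents that add atoms: tert-butyldimethylsilyl chloride, CC(C)(C)[Si](C)(C)Cl
Why: Imidazole-promoted O-silylation keeps the phenol out of the later triflation, strong-base and methylation steps and stops the ortho-prenyl phenol from closing to a chroman.

Step 3
Reactants: 4 3-[(tert-butyldimethylsilyl)oxy]-4-(3-methylbut-2-en-1-yl)benzaldehyde; 5 tetronic acid (4-hydroxyfuran-2(5H)-one)
Product: 7 3-{[3-(tert-butyldimethylsilyloxy)-4-(3-methylbut-2-en-1-yl)phenyl]methyl}-4-hydroxyfuran-2(5H)-one, via Knoevenagel adduct 6 (not isolated)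
Conditions: L-proline (20 mol%), Hantzsch ester (diethyl 2,6-dimethyl-1,4-dihydropyridine-3,5-dicarboxylate, 1.1 equiv), EtOH–CH2Cl2, rt
Reagents that add atoms: none
Why: Three-component reductive alkylation: proline-catalysed Knoevenagel condensation at C-3 of the vinylogous acid, then hydride transfer from the Hantzsch ester to the very electrophilic alkylidene dione, which installs the benzyl group without a benzyl halide and leaves the isolated prenyl alkene untouched.

Step 4
Reactants: 7 3-{[3-(tert-butyldimethylsilyloxy)-4-(3-methylbut-2-en-1-yl)phenyl]methyl}-4-hydroxyfuran-2(5H)-one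
Product: 8 4-{[3-(tert-butyldimethylsilyloxy)-4-(3-methylbut-2-en-1-yl)phenyl]methyl}-5-oxo-2,5-dihydrofuran-3-yl trifluoromethanesulfonate
Conditions: Tf2O, iPr2NEt, CH2Cl2, −78 °C
Reagents that add atoms: trifluoromethanesulfonic anhydride, O=S(=O)(OS(=O)(=O)C(F)(F)F)C(F)(F)F
Why: O-sulfonylation of the tetronic acid enol (pKa about 4) gives a β-acyl-activated vinyl triflate for cross-coupling.

Step 5
Reactants: 9 4-bromophenol
Product: 10 (4-bromophenoxy)(tert-butyl)dimethylsilane
Conditions: TBSCl, imidazole, CH2Cl2, rt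
Reagents that add atoms: tert-butyldimethylsilyl chloride, CC(C)(C)[Si](C)(C)Cl
Why: Standard silyl ether formation, so that the aryl bromide can be lithiated and the phenol stays masked until the last step.

Step 6
Reactants: 10 (4-bromophenoxy)(tert-butyl)dimethylsilane; 8 4-{[3-(tert-butyldimethylsilyloxy)-4-(3-methylbut-2-en-1-yl)phenyl]methyl}-5-oxo-2,5-dihydrofuran-3-yl trifluoromethanesulfonate
Product: 13 3-{[3-(tert-butyldimethylsilyloxy)-4-(3-methylbut-2-en-1-yl)phenyl]methyl}-4-{4-[(tert-butyldimethylsilyl)oxy]phenyl}furan-2(5H)-one, via aryllithium 11 (not isolated), via arylzinc chloride 12 (not isolated)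
Conditions: n-butyllithium, THF, −78 °C; ZnCl2, −78 °C → rt; Pd(PPh3)4 (3 mol%), 45 °C
Reagents that add atoms: none
Why: Bromine–lithium exchange, transmetalation to zinc and Negishi coupling with the activated vinyl triflate; the arylzinc does not attack the lactone, and the 3-benzyl-4-aryl pattern obtained decides which carboxyl will become the ester.

Step 7
Reactants: 13 3-{[3-(tert-butyldimethylsilyloxy)-4-(3-methylbut-2-en-1-yl)phenyl]methyl}-4-{4-[(tert-butyldimethylsilyl)oxy]phenyl}furan-2(5H)-one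
Product: 17 (2Z)-2-{4-[(tert-butyldimethylsilyl)oxy]phenyl}-3-{[3-(tert-butyldimethylsilyloxy)-4-(3-methylbut-2-en-1-yl)phenyl]methyl}-4-methoxy-4-oxobut-2-enoic acid, via potassium furanolate 14 (not isolated), via 2-methoxyfuran 15 (not isolated), via furan endoperoxide 16 (not isolated)
Conditions: KN(SiMe3)2, THF–DMPU, −78 °C; MeOTf, −78 °C; O2, tetraphenylporphyrin (1 mol%), visible light, −78 °C; iPr2NEt, −78 → 0 °C; cold pH 4 buffer work-up, acid used at once
Reagents that add atoms: methyl trifluoromethanesulfonate, COS(=O)(=O)C(F)(F)F; dioxygen, O=O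
Why: Proposed new method: γ-deprotonation gives the aromatic 2-furanolate, O-methylation by the hard methyl triflate gives the 2-methoxyfuran, singlet oxygen adds [4+2] across C-2/C-5 (electron-rich furans react at least a hundred times faster than the trisubstituted prenyl alkene), and amine-induced Kornblum–DeLaMare cleavage at the bridgehead C–H gives a hemi-orthoester alkoxide that expels the new carboxylate, so the methoxy carbon becomes CO2Me next to the benzyl-bearing carbon, C-5 becomes CO2H next to the aryl-bearing carbon and the former ring fixes the Z geometry; the closest known reactions are the photooxygenation of 2-alkoxyfurans and the base-induced conversion of furan endoperoxides into γ-hydroxybutenolides.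

Step 8
Reactants: 17 (2Z)-2-{4-[(tert-butyldimethylsilyl)oxy]phenyl}-3-{[3-(tert-butyldimethylsilyloxy)-4-(3-methylbut-2-en-1-yl)phenyl]methyl}-4-methoxy-4-oxobut-2-enoic acid
Product: 19 (2R,3R)-2-(4-hydroxyphenyl)-3-{[3-hydroxy-4-(3-methylbut-2-en-1-yl)phenyl]methyl}-4-methoxy-4-oxobutanoic acid (target), via bis-silyl ether 18 (not isolated)
Conditions: Ru(OAc)2(BINAP) (2 mol%, the antipode that gives 2R,3R), H2 (100 bar), Et3N (1 equiv), MeOH, 30 °C; then vent, KHF2 (4 equiv), MeOH, rt
Reagents that add atoms: none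
Why: Carboxylate-directed asymmetric hydrogenation of the Noyori Ru–BINAP dicarboxylate type delivers both hydrogens syn to one face of the tetrasubstituted Z-alkene, so C-2 and C-3 are set together: the Z geometry allows only the (2R,3R)/(2S,3S) pair, and the ligand enantiomer, which selects the face as with 2-arylacrylic acids, is chosen for (2R,3R); this catalyst does not reduce the isolated prenyl alkene, and bifluoride in methanol then cleaves both aryl silyl ethers without touching the ester or the stereocentres.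

## Compound list

1 | 4-bromo-3-hydroxybenzaldehyde | O=Cc1ccc(Br)c(O)c1 | starting material
2 | tributyl(3-methylbut-2-en-1-yl)stannane | CCCC[Sn](CCCC)(CCCC)CC=C(C)C | starting material
3 | 3-hydroxy-4-(3-methylbut-2-en-1-yl)benzaldehyde | O=Cc1ccc(CC=C(C)C)c(O)c1 | intermediate
4 | 3-[(tert-butyldimethylsilyl)oxy]-4-(3-methylbut-2-en-1-yl)benzaldehyde | O=Cc1ccc(CC=C(C)C)c(O[Si](C)(C)C(C)(C)C)c1 | intermediate
5 | tetronic acid (4-hydroxyfuran-2(5H)-one) | O=C1C=C(O)CO1 | starting material
6 | 3-{[3-(tert-butyldimethylsilyloxy)-4-(3-methylbut-2-en-1-yl)phenyl]methylidene}furan-2,4(3H,5H)-dione (alkene geometry not defined) | O=C1OCC(=O)C1=Cc1ccc(CC=C(C)C)c(O[Si](C)(C)C(C)(C)C)c1 | intermediate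
7 | 3-{[3-(tert-butyldimethylsilyloxy)-4-(3-methylbut-2-en-1-yl)phenyl]methyl}-4-hydroxyfuran-2(5H)-one | O=C1OCC(O)=C1Cc1ccc(CC=C(C)C)c(O[Si](C)(C)C(C)(C)C)c1 | intermediate
8 | 4-{[3-(tert-butyldimethylsilyloxy)-4-(3-methylbut-2-en-1-yl)phenyl]methyl}-5-oxo-2,5-dihydrofuran-3-yl trifluoromethanesulfonate | O=C1OCC(OS(=O)(=O)C(F)(F)F)=C1Cc1ccc(CC=C(C)C)c(O[Si](C)(C)C(C)(C)C)c1 | intermediate
9 | 4-bromophenol | Oc1ccc(Br)cc1 | starting material
10 | (4-bromophenoxy)(tert-butyl)dimethylsilane | CC(C)(C)[Si](C)(C)Oc1ccc(Br)cc1 | intermediate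
11 | {4-[(tert-butyldimethylsilyl)oxy]phenyl}lithium | [Li]c1ccc(O[Si](C)(C)C(C)(C)C)cc1 | intermediate
12 | {4-[(tert-butyldimethylsilyl)oxy]phenyl}zinc chloride | Cl[Zn]c1ccc(O[Si](C)(C)C(C)(C)C)cc1 | intermediate
13 | 3-{[3-(tert-butyldimethylsilyloxy)-4-(3-methylbut-2-en-1-yl)phenyl]methyl}-4-{4-[(tert-butyldimethylsilyl)oxy]phenyl}furan-2(5H)-one | O=C1OCC(c2ccc(O[Si](C)(C)C(C)(C)C)cc2)=C1Cc1ccc(CC=C(C)C)c(O[Si](C)(C)C(C)(C)C)c1 | intermediate
14 | potassium 3-{[3-(tert-butyldimethylsilyloxy)-4-(3-methylbut-2-en-1-yl)phenyl]methyl}-4-{4-[(tert-butyldimethylsilyl)oxy]phenyl}furan-2-olate | [K+].[O-]c1occ(-c2ccc(O[Si](C)(C)C(C)(C)C)cc2)c1Cc1ccc(CC=C(C)C)c(O[Si](C)(C)C(C)(C)C)c1 | intermediate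
15 | 2-methoxy-3-{[3-(tert-butyldimethylsilyloxy)-4-(3-methylbut-2-en-1-yl)phenyl]methyl}-4-{4-[(tert-butyldimethylsilyl)oxy]phenyl}furan | COc1occ(-c2ccc(O[Si](C)(C)C(C)(C)C)cc2)c1Cc1ccc(CC=C(C)C)c(O[Si](C)(C)C(C)(C)C)c1 | intermediate
16 | 1-methoxy-6-{[3-(tert-butyldimethylsilyloxy)-4-(3-methylbut-2-en-1-yl)phenyl]methyl}-5-{4-[(tert-butyldimethylsilyl)oxy]phenyl}-2,3,7-trioxabicyclo[2.2.1]hept-5-ene (racemic; one enantiomer drawn) | CO[C@]12OO[C@H](O1)C(c1ccc(O[Si](C)(C)C(C)(C)C)cc1)=C2Cc1ccc(CC=C(C)C)c(O[Si](C)(C)C(C)(C)C)c1 | intermediate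
17 | (2Z)-2-{4-[(tert-butyldimethylsilyl)oxy]phenyl}-3-{[3-(tert-butyldimethylsilyloxy)-4-(3-methylbut-2-en-1-yl)phenyl]methyl}-4-methoxy-4-oxobut-2-enoic acid | COC(=O)/C(Cc1ccc(CC=C(C)C)c(O[Si](C)(C)C(C)(C)C)c1)=C(\C(=O)O)c1ccc(O[Si](C)(C)C(C)(C)C)cc1 | intermediate
18 | (2R,3R)-2-{4-[(tert-butyldimethylsilyl)oxy]phenyl}-3-{[3-(tert-butyldimethylsilyloxy)-4-(3-methylbut-2-en-1-yl)phenyl]methyl}-4-methoxy-4-oxobutanoic acid | COC(=O)[C@H](Cc1ccc(CC=C(C)C)c(O[Si](C)(C)C(C)(C)C)c1)[C@@H](C(=O)O)c1ccc(O[Si](C)(C)C(C)(C)C)cc1 | intermediate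
19 | (2R,3R)-2-(4-hydroxyphenyl)-3-{[3-hydroxy-4-(3-methylbut-2-en-1-yl)phenyl]methyl}-4-methoxy-4-oxobutanoic acid | COC(=O)[C@H](Cc1ccc(CC=C(C)C)c(O)c1)[C@@H](C(=O)O)c1ccc(O)cc1 | target

## Step count and risks

Total step count: 8. Longest linear sequence: 7 steps (1 → 3 → 4 → 7 → 8 → 13 → 17 → 19; steps 1, 2, 3, 4, 6, 7, 8).

Steps most likely to fail:

Step 8. The alkene is tetrasubstituted and hindered, so turnover may be low, and Z/E or positional isomerisation before reduction would erode the diastereomer ratio. Fallback: set out from 17 and give up catalyst control. Hydrogenation with the achiral cationic complex [Rh(nbd)(dppb)]BF4 (H2 50 bar, Et3N, MeOH) is still a carboxylate-directed syn addition to the Z-alkene, so it gives only the erythro pair, the racemic 2-aryl-3-benzylsuccinic acid 4-methyl ester F1. Crystallisation with 1-phenylethylamine from ethyl acetate–heptane gives the 1-phenylethylammonium salt of the (2R,3R)-acid F2; which amine antipode crystallises the wanted acid is found by trial. Acidification with citric acid comes back to the route at 18, which is desilylated with KHF2 as in step 8.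

Step 7. The furanolate may be methylated on carbon instead of oxygen, the alkoxyfuran endoperoxide may rearrange before the base is added, and the half-ester can close to the anhydride if it is handled warm or acidic. Fallback: leave the furan and set out from 4.
- Commercial methyl 3-(4-hydroxyphenyl)-3-oxopropanoate is silylated (TBSCl, imidazole) to methyl 3-{4-[(tert-butyldimethylsilyl)oxy]phenyl}-3-oxopropanoate F3.
- Knoevenagel condensation of this with 4 (piperidinium acetate, toluene) gives the alkylidene β-keto ester F4, which the Hantzsch ester reduces in the same pot to the α-benzyl β-keto ester F5.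
- LiN(SiMe3)2 (THF, −78 °C) gives the chelated lithium (Z)-enolate F6, which N-phenylbis(trifluoromethanesulfonimide) traps as the (Z)-enol triflate F7.
- Hydroxycarbonylation (Pd(OAc)2, 1,3-bis(diphenylphosphino)propane, CO 1 atm, Et3N, DMF–H2O, 60 °C) keeps the alkene geometry and comes back to the route at 17.

Step 1. The allylic stannane can transfer with allylic transposition to give the 1,1-dimethylallyl isomer, and the unprotected electron-rich bromophenol may couple slowly. Fallback: set out from 1. Stille coupling with allyltributylstannane (Pd(PPh3)4, DMF, 90 °C), which has no regiochemical ambiguity, gives 3-hydroxy-4-(prop-2-en-1-yl)benzaldehyde F8. Cross-metathesis with excess 2-methylbut-2-ene (second-generation Grubbs catalyst, RuCl2(=CHPh)(H2IMes)(PCy3), CH2Cl2, 40 °C) turns the allyl group into prenyl and comes back to the route at 3.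

## Further compounds

F1 | step 8 | racemic (2R,3R)/(2S,3S)-2-{4-[(tert-butyldimethylsilyl)oxy]phenyl}-3-{[3-(tert-butyldimethylsilyloxy)-4-(3-methylbut-2-en-1-yl)phenyl]methyl}-4-methoxy-4-oxobutanoic acid | COC(=O)[C@H](Cc1ccc(CC=C(C)C)c(O[Si](C)(C)C(C)(C)C)c1)[C@@H](C(=O)O)c1ccc(O[Si](C)(C)C(C)(C)C)cc1.COC(=O)[C@@H](Cc1ccc(CC=C(C)C)c(O[Si](C)(C)C(C)(C)C)c1)[C@H](C(=O)O)c1ccc(O[Si](C)(C)C(C)(C)C)cc1
F2 | step 8 | 1-phenylethylammonium (2R,3R)-2-{4-[(tert-butyldimethylsilyl)oxy]phenyl}-3-{[3-(tert-butyldimethylsilyloxy)-4-(3-methylbut-2-en-1-yl)phenyl]methyl}-4-methoxy-4-oxobutanoate (the structure does not show the hand of the amine) | COC(=O)[C@H](Cc1ccc(CC=C(C)C)c(O[Si](C)(C)C(C)(C)C)c1)[C@@H](C(=O)[O-])c1ccc(O[Si](C)(C)C(C)(C)C)cc1.CC([NH3+])c1ccccc1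
F3 | step 7 | methyl 3-{4-[(tert-butyldimethylsilyl)oxy]phenyl}-3-oxopropanoate | COC(=O)CC(=O)c1ccc(O[Si](C)(C)C(C)(C)C)cc1
F4 | step 7 | methyl 2-{4-[(tert-butyldimethylsilyl)oxy]benzoyl}-3-[3-(tert-butyldimethylsilyloxy)-4-(3-methylbut-2-en-1-yl)phenyl]prop-2-enoate (alkene geometry not defined) | COC(=O)C(=Cc1ccc(CC=C(C)C)c(O[Si](C)(C)C(C)(C)C)c1)C(=O)c1ccc(O[Si](C)(C)C(C)(C)C)cc1
F5 | step 7 | methyl 2-{[3-(tert-butyldimethylsilyloxy)-4-(3-methylbut-2-en-1-yl)phenyl]methyl}-3-{4-[(tert-butyldimethylsilyl)oxy]phenyl}-3-oxopropanoate (racemic) | COC(=O)C(Cc1ccc(CC=C(C)C)c(O[Si](C)(C)C(C)(C)C)c1)C(=O)c1ccc(O[Si](C)(C)C(C)(C)C)cc1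
F6 | step 7 | lithium (Z)-enolate of F5 (enolate oxygen cis to the ester) | [Li+].COC(=O)/C(Cc1ccc(CC=C(C)C)c(O[Si](C)(C)C(C)(C)C)c1)=C(\[O-])c1ccc(O[Si](C)(C)C(C)(C)C)cc1
F7 | step 7 | methyl (2Z)-2-{[3-(tert-butyldimethylsilyloxy)-4-(3-methylbut-2-en-1-yl)phenyl]methyl}-3-{4-[(tert-butyldimethylsilyl)oxy]phenyl}-3-[(trifluoromethanesulfonyl)oxy]prop-2-enoate | COC(=O)/C(Cc1ccc(CC=C(C)C)c(O[Si](C)(C)C(C)(C)C)c1)=C(\OS(=O)(=O)C(F)(F)F)c1ccc(O[Si](C)(C)C(C)(C)C)cc1
F8 | step 1 | 3-hydroxy-4-(prop-2-en-1-yl)benzaldehyde | O=Cc1ccc(CC=C)c(O)c1
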